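**Plan**

1. Feature used: the central benzene ring alternates three oxygens (C2, C4, C6) with three carbon groups (butyryl on C1, CH2 arms on C3 and C5). A ketene carbon, a silyloxyalkyne and the C2–C3–C4 unit of a 3-silyloxycyclobutenone deliver exactly this O–C(arm)–C(O)–C(arm)–C(O)–CH run.
2. Cuts: both arm CH2–C(filicinic ring) bonds, then the aryl–butyryl bond, then the ring bonds C2–C3, C4–C5 and C1–C2 of the benzene ring.
3. Forward: two silyloxyalkynes are made from propargyl silyl ethers, one is converted with ketene into the cyclobutenone, and the benzannulation closes the benzene ring. The two filicinic rings come from dearomatising gem-dimethylation of acylphloroglucinols.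
4. The free ring CH is brominated and the butyryl group is brought in by an acid-free anionic Fries shift. The triethylsilyl arm and then the tert-butyldimethylsilyl arm are freed and joined to acetyl- and propionylfilicinic acid through quinone methides; fluoride removes the last silyl groups.
5. Stereochemistry: the target has no stereocentre. Only regiochemistry (polarisation of ketene and ynol ether) and the order in which the arms react need control; in the free triol the two arms are mirror-related, so either arm may take either filicinic acid.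

Key step: step 5

Remark: the acylfilicinic rings are drawn throughout in the enol tautomer of the target structure. TBS = tert-butyldimethylsilyl, TES = triethylsilyl, TIPS = triisopropylsilyl.

**Route**

Step 1
Reactants: 1 tert-butyldimethyl(prop-2-yn-1-yloxy)silane
Product: 4 3-(tert-butyldimethylsilyloxy)-1-(triisopropylsilyloxy)prop-1-yne, via lithium acetylide 2 (not isolated), via lithium ynolate 3 (not isolated)
Conditions: n-BuLi, THF, −78 °C; t-BuOOLi (from t-BuOOH and LiN(SiMe3)2), −78 → 0 °C; i-Pr3SiOTf, −78 → 0 °C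
Reagents that add atoms: tert-butyl hydroperoxide, CC(C)(C)OO; triisopropylsilyl triflate, CC(C)[Si](OS(=O)(=O)C(F)(F)F)(C(C)C)C(C)C
Why: Oxidation of a lithium acetylide by lithium tert-butyl peroxide is the known acetylide-to-ynolate oxidation, the bulky silyl triflate should silylate the ynolate on oxygen, and the propargylic silyl ether is too poor a leaving group to be eliminated at low temperature.

Step 2
Reactants: 4 3-(tert-butyldimethylsilyloxy)-1-(triisopropylsilyloxy)prop-1-yne; 5 acetone (ketene source)
Product: 7 2-[(tert-butyldimethylsilyloxy)methyl]-3-(triisopropylsilyloxy)cyclobut-2-en-1-one, via ketene 6 (not isolated)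
Conditions: acetone cracked in a hot-wire ketene lamp (ca. 700 °C); ketene stream passed into 4, CH2Cl2, 0 °C → rt
Reagents that add atoms: none
Why: Ketene–ynol ether (2+2) cycloaddition, in which the alkyne carbon remote from oxygen attacks the ketene carbonyl carbon, so that ring closure should place the silyloxy group on C3 and the arm on C2 of the cyclobutenone.

Step 3
Reactants: 8 prop-2-yn-1-ol
Product: 9 triethyl(prop-2-yn-1-yloxy)silane
Conditions: Et3SiCl, imidazole, CH2Cl2, 0 °C
Reagents that add atoms: chlorotriethylsilane, CC[Si](Cl)(CC)CC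
Why: Imidazole-mediated silylation of a primary alcohol is routine.

Step 4
Reactants: 9 triethyl(prop-2-yn-1-yloxy)silane
Product: 12 3-(triethylsilyloxy)-1-(triisopropylsilyloxy)prop-1-yne, via lithium acetylide 10 (not isolated), via lithium ynolate 11 (not isolated)
Conditions: n-BuLi, THF, −78 °C; t-BuOOLi (from t-BuOOH and LiN(SiMe3)2), −78 → 0 °C; i-Pr3SiOTf, −78 → 0 °C
Reagents that add atoms: tert-butyl hydroperoxide, CC(C)(C)OO; triisopropylsilyl triflate, CC(C)[Si](OS(=O)(=O)C(F)(F)F)(C(C)C)C(C)C
Why: Same acetylide-to-ynolate oxidation and O-silylation as in step 1, and the primary triethylsilyl ether should tolerate the basic, non-aqueous conditions.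

Step 5
Reactants: 7 2-[(tert-butyldimethylsilyloxy)methyl]-3-(triisopropylsilyloxy)cyclobut-2-en-1-one; 12 3-(triethylsilyloxy)-1-(triisopropylsilyloxy)prop-1-yne
Product: 17 4-[(tert-butyldimethylsilyloxy)methyl]-2-[(triethylsilyloxy)methyl]-3,5-bis(triisopropylsilyloxy)phenol, via vinylketene 13 (not isolated), via 4-vinylcyclobutenone 14 (not isolated), via dienylketene 15 (not isolated), via cyclohexadienone 16 (not isolated)
Conditions: 12 (1.3 equiv), toluene, 110 °C, sealed tube
Reagents that add atoms: none
Why: Heating opens 7 by 4π electrocyclic ring opening to the 2-silyloxyvinylketene 13, which adds the silyloxyalkyne 12 in a (2+2) cycloaddition to give the 4-vinylcyclobutenone 14; this opens again to the dienylketene 15, whose 6π electrocyclization joins the ketene carbon to the enol ether CH2 terminus, and tautomerization of cyclohexadienone 16 gives the phenol. The closest known reaction is the Danheiser benzannulation of cyclobutenones with triisopropylsilyloxyalkynes, which gives resorcinol monosilyl ethers; a 3-silyloxy-2-alkylcyclobutenone is an unusual partner within that class. The benzene ring is the only ring closed, and its mode of closure is the thermal disrotatory 6π electrocyclization of 15; the four-membered ring of 14 is transient. No stereocentre is set, since the quaternary carbon of 14 forms as a racemate and is lost in the next ring opening. The step needs a single regiochemistry in the (2+2) addition, and the polarization of both partners secures it: the alkyne carbon remote from oxygen is the nucleophile and bonds to the electrophilic ketene carbonyl carbon, which places the triethylsilyl arm ortho and the silyloxy group meta to the new hydroxyl. A small excess of 12 should keep the vinylketene from acylating the product phenol, and the nucleophilic enol ether terminus of 15 is electronically matched to the ketene carbon in the ring closure.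

Step 6
Reactants: 17 4-[(tert-butyldimethylsilyloxy)methyl]-2-[(triethylsilyloxy)methyl]-3,5-bis(triisopropylsilyloxy)phenol
Product: 18 6-bromo-4-[(tert-butyldimethylsilyloxy)methyl]-2-[(triethylsilyloxy)methyl]-3,5-bis(triisopropylsilyloxy)phenol
Conditions: N-bromosuccinimide (1.0 equiv), CH2Cl2, −78 °C
Reagents that add atoms: N-bromosuccinimide, O=C1CCC(=O)N1Br
Why: Electrophilic aromatic bromination should occur at the only unsubstituted ring carbon, which is ortho to the free hydroxyl and ortho and para to the two silyloxy groups, at low temperature and without acid.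

Step 7
Reactants: 18 6-bromo-4-[(tert-butyldimethylsilyloxy)methyl]-2-[(triethylsilyloxy)methyl]-3,5-bis(triisopropylsilyloxy)phenol; 19 butanoyl chloride
Product: 20 6-bromo-4-[(tert-butyldimethylsilyloxy)methyl]-2-[(triethylsilyloxy)methyl]-3,5-bis(triisopropylsilyloxy)phenyl butanoate
Conditions: Et3N, 4-(dimethylamino)pyridine (cat.), CH2Cl2, 0 °C
Reagents that add atoms: none
Why: Amine-catalysed O-acylation of a phenol is routine even for a doubly ortho-substituted phenol, and none of the ether arms carries a leaving group that the phenoxide could expel.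

Step 8
Reactants: 20 6-bromo-4-[(tert-butyldimethylsilyloxy)methyl]-2-[(triethylsilyloxy)methyl]-3,5-bis(triisopropylsilyloxy)phenyl butanoate
Product: 22 1-[2-hydroxy-3-[(triethylsilyloxy)methyl]-5-[(tert-butyldimethylsilyloxy)methyl]-4,6-bis(triisopropylsilyloxy)phenyl]butan-1-one, via aryllithium 21 (not isolated)
Conditions: t-BuLi (2.1 equiv), THF, −95 → −40 °C; H2O work-up
Reagents that add atoms: none
Why: Bromine–lithium exchange gives an aryllithium that attacks the neighbouring ester carbonyl, and this anionic Fries (1,3 O→C acyl) shift should deliver the o-hydroxyaryl ketone without the Lewis acid of a Friedel–Crafts acylation, which the electron-rich benzylic silyl ethers would not survive.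

Step 9
Reactants: 23 1-(2,4,6-trihydroxyphenyl)ethan-1-one
Product: 24 acetylfilicinic acid (2-acetyl-3,5-dihydroxy-4,4-dimethylcyclohexa-2,5-dien-1-one)
Conditions: NaOMe, MeI, MeOH, 0 °C → rt
Reagents that add atoms: iodomethane, CI
Why: Base-mediated C-methylation of an acylphloroglucinol is the classical acylfilicinic acid synthesis, the second methyl group entering at the same ring carbon and dearomatising the ring to the gem-dimethyl β-triketone, with over-methylated by-products to be separated.

Step 10
Reactants: 25 1-(2,4,6-trihydroxyphenyl)propan-1-one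
Product: 26 propionylfilicinic acid (3,5-dihydroxy-4,4-dimethyl-2-propanoylcyclohexa-2,5-dien-1-one)
Conditions: NaOMe, MeI, MeOH, 0 °C → rt
Reagents that add atoms: iodomethane, CI
Why: Same dearomatising gem-dimethylation as in step 9.

Step 11
Reactants: 22 1-[2-hydroxy-3-[(triethylsilyloxy)methyl]-5-[(tert-butyldimethylsilyloxy)methyl]-4,6-bis(triisopropylsilyloxy)phenyl]butan-1-one
Product: 27 1-[2-hydroxy-3-(hydroxymethyl)-5-[(tert-butyldimethylsilyloxy)methyl]-4,6-bis(triisopropylsilyloxy)phenyl]butan-1-one
Conditions: HF·pyridine, pyridine, THF, 0 °C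
Reagents that add atoms: none
Why: Selective desilylation with buffered HF·pyridine should cleave the primary triethylsilyl ether much faster than the primary tert-butyldimethylsilyl ether and the aryl triisopropylsilyl ethers, in a medium too weakly acidic to ionise the benzylic alcohol.

Step 12
Reactants: 27 1-[2-hydroxy-3-(hydroxymethyl)-5-[(tert-butyldimethylsilyloxy)methyl]-4,6-bis(triisopropylsilyloxy)phenyl]butan-1-one; 24 acetylfilicinic acid
Product: 29 2-acetyl-6-{[3-butanoyl-2-hydroxy-5-[(tert-butyldimethylsilyloxy)methyl]-4,6-bis(triisopropylsilyloxy)phenyl]methyl}-3,5-dihydroxy-4,4-dimethylcyclohexa-2,5-dien-1-one, via o-quinone methide 28 (not isolated)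
Conditions: 24 (1.5 equiv), (PhO)2P(O)OH (10 mol %), 4 Å molecular sieves, CH2Cl2, rt
Reagents that add atoms: none
Why: Brønsted acid-catalysed dehydration of the o-hydroxybenzyl alcohol to the o-quinone methide and Michael addition of the enolic ring carbon of the acylfilicinic acid should give the methylene bridge, while the silyl ether of the second arm, with its hindered and weakly basic oxygen, should not ionise.

Step 13
Reactants: 29 the mono-bridged compound from step 12
Product: 30 2-acetyl-6-{[3-butanoyl-2-hydroxy-5-(hydroxymethyl)-4,6-bis(triisopropylsilyloxy)phenyl]methyl}-3,5-dihydroxy-4,4-dimethylcyclohexa-2,5-dien-1-one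
Conditions: HF·pyridine, pyridine, THF, rt
Reagents that add atoms: none
Why: Longer exposure to HF·pyridine should remove the primary tert-butyldimethylsilyl ether while the hindered aryl triisopropylsilyl ethers stay, since acidic fluoride cleaves alkyl silyl ethers faster than aryl silyl ethers.

Step 14
Reactants: 30 the benzylic alcohol from step 13; 26 propionylfilicinic acid
Product: 32 the doubly bridged compound, that is 33 with triisopropylsilyl ethers on the two central-ring hydroxyls that flank the propionylfilicinic arm, via p-quinone methide 31 (not isolated)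
Conditions: 26 (1.5 equiv), (PhO)2P(O)OH (10 mol %), 4 Å molecular sieves, ClCH2CH2Cl, 40 °C
Reagents that add atoms: none
Why: Acid-catalysed ionisation of the p-hydroxybenzyl alcohol should give a para-quinone methide that the propionylfilicinic acid traps at carbon by 1,6-addition as in step 12, and the absence of base keeps the first bridge from scrambling by retro-Michael cleavage (rottlerone change).

Step 15
Reactants: 32 the doubly bridged bis(triisopropylsilyl) ether
Product: 33 the target, 2-acetyl-6-{[3-butanoyl-5-[(2,4-dihydroxy-3,3-dimethyl-6-oxo-5-propanoylcyclohexa-1,4-dien-1-yl)methyl]-2,4,6-trihydroxyphenyl]methyl}-3,5-dihydroxy-4,4-dimethylcyclohexa-2,5-dien-1-one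
Conditions: Bu4NF, AcOH (1:1), THF, 0 °C → rt
Reagents that add atoms: none
Why: Fluoride-mediated cleavage of aryl silyl ethers is routine, and buffering with acetic acid should keep the phenols protonated so that the methylene bridges are not opened.

**Compound list**

1 | tert-butyldimethyl(prop-2-yn-1-yloxy)silane | C#CCO[Si](C)(C)C(C)(C)C | starting material
2 | lithium acetylide of 1 | [Li]C#CCO[Si](C)(C)C(C)(C)C | intermediate
3 | lithium ynolate, lithium 3-(tert-butyldimethylsilyloxy)prop-1-yn-1-olate | [Li]OC#CCO[Si](C)(C)C(C)(C)C | intermediate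
4 | 3-(tert-butyldimethylsilyloxy)-1-(triisopropylsilyloxy)prop-1-yne | CC(C)[Si](OC#CCO[Si](C)(C)C(C)(C)C)(C(C)C)C(C)C | intermediate
5 | acetone | CC(C)=O | starting material
6 | ketene | C=C=O | intermediate
7 | 2-[(tert-butyldimethylsilyloxy)methyl]-3-(triisopropylsilyloxy)cyclobut-2-en-1-one | O=C1CC(O[Si](C(C)C)(C(C)C)C(C)C)=C1CO[Si](C)(C)C(C)(C)C | intermediate
8 | prop-2-yn-1-ol | C#CCO | starting material
9 | triethyl(prop-2-yn-1-yloxy)silane | C#CCO[Si](CC)(CC)CC | intermediate
10 | lithium acetylide of 9 | [Li]C#CCO[Si](CC)(CC)CC | intermediate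
11 | lithium ynolate, lithium 3-(triethylsilyloxy)prop-1-yn-1-olate | [Li]OC#CCO[Si](CC)(CC)CC | intermediate
12 | 3-(triethylsilyloxy)-1-(triisopropylsilyloxy)prop-1-yne | CC[Si](CC)(CC)OCC#CO[Si](C(C)C)(C(C)C)C(C)C | intermediate
13 | vinylketene, 2-[(TBS-oxy)methyl]-3-(TIPS-oxy)buta-1,3-dien-1-one | C=C(O[Si](C(C)C)(C(C)C)C(C)C)C(CO[Si](C)(C)C(C)(C)C)=C=O | intermediate
14 | 4-vinylcyclobutenone, 4-[(TBS-oxy)methyl]-2-[(TES-oxy)methyl]-3-(TIPS-oxy)-4-[1-(TIPS-oxy)ethenyl]cyclobut-2-en-1-one (racemic) | C=C(O[Si](C(C)C)(C(C)C)C(C)C)C1(CO[Si](C)(C)C(C)(C)C)C(=O)C(CO[Si](CC)(CC)CC)=C1O[Si](C(C)C)(C(C)C)C(C)C | intermediate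
15 | dienylketene, 4-[(TBS-oxy)methyl]-2-[(TES-oxy)methyl]-3,5-bis(TIPS-oxy)hexa-1,3,5-trien-1-one, ketene and vinyl groups cis on the central double bond | O=C=C(CO[Si](CC)(CC)CC)/C(O[Si](C(C)C)(C(C)C)C(C)C)=C(\C(=C)O[Si](C(C)C)(C(C)C)C(C)C)CO[Si](C)(C)C(C)(C)C | intermediate
16 | cyclohexadienone, 4-[(TBS-oxy)methyl]-2-[(TES-oxy)methyl]-3,5-bis(TIPS-oxy)cyclohexa-2,4-dien-1-one | O=C1CC(O[Si](C(C)C)(C(C)C)C(C)C)=C(CO[Si](C)(C)C(C)(C)C)C(O[Si](C(C)C)(C(C)C)C(C)C)=C1CO[Si](CC)(CC)CC | intermediate
17 | 4-[(tert-butyldimethylsilyloxy)methyl]-2-[(triethylsilyloxy)methyl]-3,5-bis(triisopropylsilyloxy)phenol | Oc1cc(O[Si](C(C)C)(C(C)C)C(C)C)c(CO[Si](C)(C)C(C)(C)C)c(O[Si](C(C)C)(C(C)C)C(C)C)c1CO[Si](CC)(CC)CC | intermediate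
18 | 6-bromo-4-[(tert-butyldimethylsilyloxy)methyl]-2-[(triethylsilyloxy)methyl]-3,5-bis(triisopropylsilyloxy)phenol | Oc1c(Br)c(O[Si](C(C)C)(C(C)C)C(C)C)c(CO[Si](C)(C)C(C)(C)C)c(O[Si](C(C)C)(C(C)C)C(C)C)c1CO[Si](CC)(CC)CC | intermediate
19 | butanoyl chloride | CCCC(Cl)=O | starting material
20 | 6-bromo-4-[(tert-butyldimethylsilyloxy)methyl]-2-[(triethylsilyloxy)methyl]-3,5-bis(triisopropylsilyloxy)phenyl butanoate | CCCC(=O)Oc1c(Br)c(O[Si](C(C)C)(C(C)C)C(C)C)c(CO[Si](C)(C)C(C)(C)C)c(O[Si](C(C)C)(C(C)C)C(C)C)c1CO[Si](CC)(CC)CC | intermediate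
21 | aryllithium, 6-lithio analogue of 20 | CCCC(=O)Oc1c([Li])c(O[Si](C(C)C)(C(C)C)C(C)C)c(CO[Si](C)(C)C(C)(C)C)c(O[Si](C(C)C)(C(C)C)C(C)C)c1CO[Si](CC)(CC)CC | intermediate
22 | 1-[2-hydroxy-3-[(triethylsilyloxy)methyl]-5-[(tert-butyldimethylsilyloxy)methyl]-4,6-bis(triisopropylsilyloxy)phenyl]butan-1-one | CCCC(=O)c1c(O)c(CO[Si](CC)(CC)CC)c(O[Si](C(C)C)(C(C)C)C(C)C)c(CO[Si](C)(C)C(C)(C)C)c1O[Si](C(C)C)(C(C)C)C(C)C | intermediate
23 | 1-(2,4,6-trihydroxyphenyl)ethan-1-one | CC(=O)c1c(O)cc(O)cc1O | starting material
24 | acetylfilicinic acid, 2-acetyl-3,5-dihydroxy-4,4-dimethylcyclohexa-2,5-dien-1-one | CC(=O)C1=C(O)C(C)(C)C(O)=CC1=O | intermediate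
25 | 1-(2,4,6-trihydroxyphenyl)propan-1-one | CCC(=O)c1c(O)cc(O)cc1O | starting material
26 | propionylfilicinic acid, 3,5-dihydroxy-4,4-dimethyl-2-propanoylcyclohexa-2,5-dien-1-one | CCC(=O)C1=C(O)C(C)(C)C(O)=CC1=O | intermediate
27 | 1-[2-hydroxy-3-(hydroxymethyl)-5-[(tert-butyldimethylsilyloxy)methyl]-4,6-bis(triisopropylsilyloxy)phenyl]butan-1-one | CCCC(=O)c1c(O)c(CO)c(O[Si](C(C)C)(C(C)C)C(C)C)c(CO[Si](C)(C)C(C)(C)C)c1O[Si](C(C)C)(C(C)C)C(C)C | intermediate
28 | o-quinone methide, 2-butanoyl-6-methylidene-4-[(TBS-oxy)methyl]-3,5-bis(TIPS-oxy)cyclohexa-2,4-dien-1-one | C=C1C(=O)C(C(=O)CCC)=C(O[Si](C(C)C)(C(C)C)C(C)C)C(CO[Si](C)(C)C(C)(C)C)=C1O[Si](C(C)C)(C(C)C)C(C)C | intermediate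
29 | 2-acetyl-6-{[3-butanoyl-2-hydroxy-5-[(tert-butyldimethylsilyloxy)methyl]-4,6-bis(triisopropylsilyloxy)phenyl]methyl}-3,5-dihydroxy-4,4-dimethylcyclohexa-2,5-dien-1-one | CCCC(=O)c1c(O)c(CC2=C(O)C(C)(C)C(O)=C(C(C)=O)C2=O)c(O[Si](C(C)C)(C(C)C)C(C)C)c(CO[Si](C)(C)C(C)(C)C)c1O[Si](C(C)C)(C(C)C)C(C)C | intermediate
30 | 2-acetyl-6-{[3-butanoyl-2-hydroxy-5-(hydroxymethyl)-4,6-bis(triisopropylsilyloxy)phenyl]methyl}-3,5-dihydroxy-4,4-dimethylcyclohexa-2,5-dien-1-one | CCCC(=O)c1c(O)c(CC2=C(O)C(C)(C)C(O)=C(C(C)=O)C2=O)c(O[Si](C(C)C)(C(C)C)C(C)C)c(CO)c1O[Si](C(C)C)(C(C)C)C(C)C | intermediate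
31 | p-quinone methide, 2-butanoyl-4-methylidene-3,5-bis(TIPS-oxy)cyclohexa-2,5-dien-1-one carrying the acetylfilicinic-methyl group on C6 | C=C1C(O[Si](C(C)C)(C(C)C)C(C)C)=C(CC2=C(O)C(C)(C)C(O)=C(C(C)=O)C2=O)C(=O)C(C(=O)CCC)=C1O[Si](C(C)C)(C(C)C)C(C)C | intermediate
32 | doubly bridged compound, 33 with triisopropylsilyl ethers on the two central-ring hydroxyls flanking the propionylfilicinic arm | CCCC(=O)c1c(O)c(CC2=C(O)C(C)(C)C(O)=C(C(C)=O)C2=O)c(O[Si](C(C)C)(C(C)C)C(C)C)c(CC2=C(O)C(C)(C)C(O)=C(C(=O)CC)C2=O)c1O[Si](C(C)C)(C(C)C)C(C)C | intermediate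
33 | target, butyrylphloroglucinol bridged by CH2 to acetylfilicinic acid on one side and to propionylfilicinic acid on the other (no stereocentres) | CCCC(=O)c1c(O)c(CC2=C(O)C(C)(C)C(O)=C(C(C)=O)C2=O)c(O)c(CC2=C(O)C(C)(C)C(O)=C(C(=O)CC)C2=O)c1O | target

**Count and risks**

Total step count: 15. Longest linear sequence: 11 steps (steps 1, 2, 5, 6, 7, 8, 11, 12, 13, 14, 15; the branch through steps 3 and 4 is equally long).

Steps most likely to fail:

- **Step 5.** The vinylogous silyl ester 7 may open too slowly, so that the vinylketene is lost to dimerisation or to acylation of the product phenol, and the o-hydroxybenzyl silyl ether of the product may lose silanol thermally. Fallback: abandon the benzannulation and use the classical formaldehyde assembly of this compound class. It sets out from 24 and 26 and comes back to the route at 33. Purchased 1-(2,4,6-trihydroxyphenyl)butan-1-one F1, used in excess, is condensed with 24 and aqueous formaldehyde in dilute aqueous NaOH at 0 °C to give the mono-bridged compound 2-acetyl-6-[(3-butanoyl-2,4,6-trihydroxyphenyl)methyl]-3,5-dihydroxy-4,4-dimethylcyclohexa-2,5-dien-1-one F2. A second formaldehyde condensation of F2 with 26 under the same conditions should give 33. This gives up the differentiation of the arms: the products are statistical, have to be separated, and the reaction times must be short to limit scrambling of the bridges in base.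

- **Step 8.** The aryllithium may undergo migration of the neighbouring silyl group from oxygen to carbon (retro-Brook shift), or the alkyllithium may add to the ester before exchange. Fallback: a photochemical Fries shift, which needs no organometallic. It sets out from 17 and comes back at 22. Phenol 17 is acylated with 19 (Et3N, 4-(dimethylamino)pyridine, CH2Cl2) to 4-[(tert-butyldimethylsilyloxy)methyl]-2-[(triethylsilyloxy)methyl]-3,5-bis(triisopropylsilyloxy)phenyl butanoate F3. Irradiation of F3 (254 nm, cyclohexane) should move the acyl group through the radical pair to the only free ortho carbon and give 22 directly; steps 6 and 7 are then not needed.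

- **Step 14.** Ionisation at a benzylic carbon flanked by two bulky silyloxy groups may be sluggish, so that aryl silyl ethers are lost or the triketone is alkylated on oxygen first. Fallback: an anionic, fluoride-triggered quinone methide formation in place of the acid-catalysed one. It sets out from 29 and comes back at 33. Compound 29 is treated with unbuffered Bu4NF in THF at 0 °C in the presence of 26. Fluoride should strip the three silyl groups, the freed phenoxide should expel the benzylic oxygen to give the quinone methide, and the enolate of 26 should trap it. The reaction is quenched early with AcOH to limit base-induced scrambling of the first bridge. This fallback replaces steps 13 to 15 and makes no compound outside the list (F0).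

**Further compounds**

F1 | step 5 | 1-(2,4,6-trihydroxyphenyl)butan-1-one | CCCC(=O)c1c(O)cc(O)cc1O
F2 | step 5 | 2-acetyl-6-[(3-butanoyl-2,4,6-trihydroxyphenyl)methyl]-3,5-dihydroxy-4,4-dimethylcyclohexa-2,5-dien-1-one | CCCC(=O)c1c(O)cc(O)c(CC2=C(O)C(C)(C)C(O)=C(C(C)=O)C2=O)c1O
F3 | step 8 | 4-[(tert-butyldimethylsilyloxy)methyl]-2-[(triethylsilyloxy)methyl]-3,5-bis(triisopropylsilyloxy)phenyl butanoate | CCCC(=O)Oc1cc(O[Si](C(C)C)(C(C)C)C(C)C)c(CO[Si](C)(C)C(C)(C)C)c(O[Si](C(C)C)(C(C)C)C(C)C)c1CO[Si](CC)(CC)CC
F0 | step 14 | none | none
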